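**Retrosynthetic overview**

- The quinone ring is numbered C1 (C=O), C2 (OMe), C3 (2-(2-methylbut-3-en-2-yl)indol-3-yl), C4 (C=O), C5 (OMe), C6 (indol-3-yl). N-Deprotection and hydroquinone oxidation lead back to a hexasubstituted 4-silyloxyphenol.
- Key disconnection C1–C6. C1–C4, with the oxygen on C4, are the four carbons of a 4-silyloxycyclobutenone (a masked vinylketene), and C5(OMe)=C6(H)(indolyl) is a methyl enol ether. Thermal 4π opening and 6π closure therefore join the ketene carbon C1 to C6, and the ring aromatises.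
- The cyclobutenone comes from dimethyl squarate by two successive organolithium additions (an α-methoxyvinyllithium, then the 2-substituted 3-lithioindole) and a 1,3-carbonyl transposition that fixes the 2,5-dimethoxy pattern.
- The vinyllithium comes from 3-bromo-1-(triisopropylsilyl)indole via an ynol ether and hydrostannation. The lithioindole comes from o-toluidine by Madelung synthesis, bromination and Boc protection.
- Ring order: the substituted indole ring first (Madelung), then elaboration of the squarate four-membered ring, and the six-membered quinone carbocycle last.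

Key step: step 9

Remark: the target is achiral; every intermediate with an sp3 ring carbon forms as a racemate (or diastereomer mixture), and these centres become sp2 before the end. TIPS = triisopropylsilyl, TES = triethylsilyl, Boc = tert-butoxycarbonyl.

**Step 1**
Reactants: 1 2-methylaniline (o-toluidine); 2 2,2-dimethylbut-3-enoic acid
Product: 4 N-(2-methylphenyl)-2,2-dimethylbut-3-enamide, via acid chloride 3 (not isolated)
Conditions: 2, (COCl)2, DMF (cat.), CH2Cl2, 0 °C → rt; then 1, Et3N, CH2Cl2, 0 °C → rt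
Reagents that add atoms: none
Why: Acid chloride formation and N-acylation of the aniline (amide formation); the α-quaternary, non-enolisable acyl chloride should acylate cleanly.

**Step 2**
Reactants: 4 N-(2-methylphenyl)-2,2-dimethylbut-3-enamide
Product: 6 2-(2-methylbut-3-en-2-yl)-1H-indole, via dilithiated amide 5 (not isolated)
Conditions: n-BuLi (3 equiv), THF, −20 °C → rt; aq NH4Cl
Reagents that add atoms: none
Why: Madelung indole synthesis in its organolithium variant: N- and benzylic lithiation gives 5, whose benzylic carbanion adds to the non-enolisable amide carbonyl and dehydrates to the 2-tert-alkylindole, as is known for N-pivaloyl-o-toluidine.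

**Step 3**
Reactants: 6 2-(2-methylbut-3-en-2-yl)-1H-indole
Product: 7 3-bromo-2-(2-methylbut-3-en-2-yl)-1H-indole
Conditions: NBS (1.0 equiv), THF, −78 °C → 0 °C
Reagents that add atoms: N-bromosuccinimide, O=C1CCC(=O)N1Br
Why: Electrophilic aromatic bromination at indole C3, which is far more nucleophilic than the terminal alkene.

**Step 4**
Reactants: 7 3-bromo-2-(2-methylbut-3-en-2-yl)-1H-indole
Product: 8 tert-butyl 3-bromo-2-(2-methylbut-3-en-2-yl)indole-1-carboxylate
Conditions: Boc2O, DMAP (cat.), MeCN, rt → 40 °C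
Reagents that add atoms: di-tert-butyl dicarbonate, CC(C)(C)OC(=O)OC(=O)OC(C)(C)C
Why: DMAP-catalysed N-acylation (carbamate protection) removes the acidic N–H before halogen–lithium exchange and should also stabilise the bromoindole.

**Step 5**
Reactants: 9 3-bromo-1-(triisopropylsilyl)indole; 10 2-chloro-1,1-dimethoxyethane
Product: 13 3-(methoxyethynyl)-1-(triisopropylsilyl)indole, via lithium methoxyacetylide 11 (not isolated), via alkynylzinc chloride 12 (not isolated)
Conditions: 10, LiN(i-Pr)2 (3 equiv), THF, −78 → 0 °C; ZnCl2, 0 °C; then 9, Pd(P(t-Bu)3)2 (3 mol %), THF, rt → 40 °C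
Reagents that add atoms: none
Why: Twofold base-induced elimination of the chloroacetal gives the metallated methoxyacetylene (the classical methoxyacetylene preparation), which after transmetalation to zinc should undergo Negishi coupling with the 3-bromoindole under zerovalent palladium catalysis.

**Step 6**
Reactants: 13 3-(methoxyethynyl)-1-(triisopropylsilyl)indole
Product: 14 3-[(E)-2-methoxy-2-(tributylstannyl)ethenyl]-1-(triisopropylsilyl)indole
Conditions: Bu3SnH (slow addition), Pd(PPh3)4 (2 mol %), THF, 0 °C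
Reagents that add atoms: tributyltin hydride, CCCC[SnH](CCCC)CCCC
Why: Palladium-catalysed syn-hydrostannation of a 1-alkoxyalkyne, which should place tin on the oxygen-bearing carbon and hydrogen on the indole-bearing carbon, so that tin is trans to the indole (E).

**Step 7**
Reactants: 14 3-[(E)-2-methoxy-2-(tributylstannyl)ethenyl]-1-(triisopropylsilyl)indole; 15 dimethyl squarate
Product: 18 4-[(Z)-1-methoxy-2-(1-TIPS-indol-3-yl)ethenyl]-2,3-dimethoxy-4-(triethylsilyloxy)cyclobut-2-en-1-one (racemic), via alkenyllithium 16 (not isolated), via lithium alkoxide 17 (not isolated)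
Conditions: n-BuLi (1.0 equiv), THF, −78 °C; cannulate into 15, THF, −78 °C; Et3SiOTf, −78 → 0 °C
Reagents that add atoms: triethylsilyl trifluoromethanesulfonate, CC[Si](CC)(CC)OS(=O)(=O)C(F)(F)F
Why: Tin–lithium exchange with retention gives α-methoxyvinyllithium 16, which should add 1,2 to one carbonyl of the symmetric squarate (organolithium addition to a squaric ester; the adduct alkoxide is a deactivated vinylogous ester and resists a second addition), and O-silylation caps the tertiary alkoxide; the new centre forms as a racemate.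

**Step 8**
Reactants: 8 tert-butyl 3-bromo-2-(2-methylbut-3-en-2-yl)indole-1-carboxylate; 18 the silyloxycyclobutenone from step 7
Product: 22 4-[(Z)-1-methoxy-2-(1-TIPS-indol-3-yl)ethenyl]-2-methoxy-3-[1-Boc-2-(2-methylbut-3-en-2-yl)indol-3-yl]-4-(triethylsilyloxy)cyclobut-2-en-1-one (racemic), via aryllithium 19 (not isolated), via lithium alkoxide 20 (not isolated), via trifluoroacetate 21 (not isolated)
Conditions: 8, t-BuLi (2 equiv), THF, −78 °C; 18, −78 → −40 °C; (CF3CO)2O, −78 °C; aq NaHCO3, 0 °C
Reagents that add atoms: water, O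
Why: Bromine–lithium exchange gives 19, which should add 1,2 to the vinylogous-ester carbonyl of 18; trifluoroacetylation of alkoxide 20 then triggers ionisation to an indolyl-stabilised dimethoxycyclobutenyl cation whose hydrolysis at the distal methoxy-bearing carbon gives the transposed enone (Stork–Danheiser-type 1,3-carbonyl transposition), placing the indole on C3 and the surviving methoxy group on C2, while the carbinol centre of 20 becomes sp2 so its configuration does not matter.

**Step 9**
Reactants: 22 the 2-methoxy-3-indolyl-4-(methoxyvinyl)-4-silyloxycyclobutenone from step 8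
Product: 25 2,5-dimethoxy-3-[1-Boc-2-(2-methylbut-3-en-2-yl)indol-3-yl]-6-(1-TIPS-indol-3-yl)-4-(triethylsilyloxy)phenol, via dienylketene 23 (not isolated), via cyclohexadienone 24 (not isolated)
Conditions: toluene (degassed), 110 °C
Reagents that add atoms: none
Why: Heating should open the cyclobutenone by conrotatory 4π-electrocyclic cleavage of the C1–C4 bond to vinylketene 23, the silyloxy donor on C4 rotating outward so that the methoxyvinyl group ends up cis to the ketene. Disrotatory 6π-electrocyclisation then joins the electrophilic ketene carbon (future quinone C1) to the nucleophilic enol-ether β-carbon that bears the indol-3-yl group (future C6), closing the six-membered carbocycle to dienone 24, and enolisation of its C6–H gives phenol 25. The closest known reaction type is the thermal ring expansion of 4-alkenyl-4-hydroxy- or 4-silyloxycyclobutenones to hydroquinones (the alkenyl variant of the Moore rearrangement), a class that includes α-alkoxyalkenyl substrates. The only new stereocentre (C6 of 24, racemic) is destroyed on aromatisation, and the enol-ether geometry is erased as well. The step needs torquoselective opening and a single mode of closure: the oxygen substituent on C4 secures the first, and the second follows because the hindered indole sits on C3, not C4, so only the methoxyvinyl group can reach the ketene, which fixes the 2,5-dimethoxy-3,6-diaryl pattern.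

**Step 10**
Reactants: 25 the silyloxyphenol from step 9
Product: 27 tert-butyl 3-[4-(1H-indol-3-yl)-2,5-dimethoxy-3,6-dioxocyclohexa-1,4-dien-1-yl]-2-(2-methylbut-3-en-2-yl)indole-1-carboxylate, via hydroquinone 26 (not isolated)
Conditions: Bu4NF, AcOH, THF, 0 °C (argon); then Ag2O, MgSO4, Et2O, rt
Reagents that add atoms: none
Why: Fluoride desilylation cleaves the aryl O–Si and indole N–Si bonds, and the electron-rich hydroquinone 26 should be oxidised by Ag2O to the para-quinone (hydroquinone-to-quinone oxidation, tolerated by indoles).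

**Step 11**
Reactants: 27 the N-Boc quinone from step 10
Product: 28 2,5-dimethoxy-3-(1H-indol-3-yl)-6-[2-(2-methylbut-3-en-2-yl)-1H-indol-3-yl]cyclohexa-2,5-diene-1,4-dione (target)
Conditions: NaOMe (0.3 equiv), MeOH–THF (dry, argon), 0 °C → rt
Reagents that add atoms: none
Why: Methoxide-catalysed methanolysis of the activated indole N-carbamate; methoxide attack at the methoxy-bearing quinone carbons is degenerate, so the two vinylogous ester groups should survive.

**Compound list**

1 | 2-methylaniline | Cc1ccccc1N | starting material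
2 | 2,2-dimethylbut-3-enoic acid | C=CC(C)(C)C(=O)O | starting material
3 | 2,2-dimethylbut-3-enoyl chloride | C=CC(C)(C)C(Cl)=O | intermediate
4 | N-(2-methylphenyl)-2,2-dimethylbut-3-enamide | C=CC(C)(C)C(=O)Nc1ccccc1C | intermediate
5 | N,benzylic-dilithiated 4 | [Li]Cc1ccccc1N([Li])C(=O)C(C)(C)C=C | intermediate
6 | 2-(2-methylbut-3-en-2-yl)-1H-indole | C=CC(C)(C)c1cc2ccccc2[nH]1 | intermediate
7 | 3-bromo-2-(2-methylbut-3-en-2-yl)-1H-indole | C=CC(C)(C)c1[nH]c2ccccc2c1Br | intermediate
8 | tert-butyl 3-bromo-2-(2-methylbut-3-en-2-yl)indole-1-carboxylate | C=CC(C)(C)c1c(Br)c2ccccc2n1C(=O)OC(C)(C)C | intermediate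
9 | 3-bromo-1-(triisopropylsilyl)indole | CC(C)[Si](C(C)C)(C(C)C)n1cc(Br)c2ccccc21 | starting material
10 | 2-chloro-1,1-dimethoxyethane | COC(CCl)OC | starting material
11 | lithium methoxyacetylide | [Li]C#COC | intermediate
12 | chloro(methoxyethynyl)zinc | COC#C[Zn]Cl | intermediate
13 | 3-(methoxyethynyl)-1-(triisopropylsilyl)indole | COC#Cc1cn([Si](C(C)C)(C(C)C)C(C)C)c2ccccc12 | intermediate
14 | 3-[(E)-2-methoxy-2-(tributylstannyl)ethenyl]-1-(triisopropylsilyl)indole | CO/C(=C\c1cn([Si](C(C)C)(C(C)C)C(C)C)c2ccccc12)[Sn](CCCC)(CCCC)CCCC | intermediate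
15 | dimethyl squarate (3,4-dimethoxycyclobut-3-ene-1,2-dione) | COC1=C(OC)C(=O)C1=O | starting material
16 | [(Z)-1-methoxy-2-(1-TIPS-indol-3-yl)ethenyl]lithium | CO/C([Li])=C\c1cn([Si](C(C)C)(C(C)C)C(C)C)c2ccccc12 | intermediate
17 | lithium alkoxide of the squarate mono-adduct (racemic) | CO/C(=C\c1cn([Si](C(C)C)(C(C)C)C(C)C)c2ccccc12)C1(O[Li])C(=O)C(OC)=C1OC | intermediate
18 | 4-[(Z)-1-methoxy-2-(1-TIPS-indol-3-yl)ethenyl]-2,3-dimethoxy-4-(triethylsilyloxy)cyclobut-2-en-1-one (racemic) | CO/C(=C\c1cn([Si](C(C)C)(C(C)C)C(C)C)c2ccccc12)C1(O[Si](CC)(CC)CC)C(=O)C(OC)=C1OC | intermediate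
19 | tert-butyl 3-lithio-2-(2-methylbut-3-en-2-yl)indole-1-carboxylate | C=CC(C)(C)c1c([Li])c2ccccc2n1C(=O)OC(C)(C)C | intermediate
20 | lithium alkoxide of the 1,2-adduct of 19 to 18 (diastereomer mixture, racemic) | CO/C(=C\c1cn([Si](C(C)C)(C(C)C)C(C)C)c2ccccc12)C1(O[Si](CC)(CC)CC)C(O[Li])(c2c(C(C)(C)C=C)n(C(=O)OC(C)(C)C)c3ccccc23)C(OC)=C1OC | intermediate
21 | trifluoroacetate ester of that adduct (diastereomer mixture, racemic) | CO/C(=C\c1cn([Si](C(C)C)(C(C)C)C(C)C)c2ccccc12)C1(O[Si](CC)(CC)CC)C(OC(=O)C(F)(F)F)(c2c(C(C)(C)C=C)n(C(=O)OC(C)(C)C)c3ccccc23)C(OC)=C1OC | intermediate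
22 | 4-[(Z)-1-methoxy-2-(1-TIPS-indol-3-yl)ethenyl]-2-methoxy-3-[1-Boc-2-(2-methylbut-3-en-2-yl)indol-3-yl]-4-(triethylsilyloxy)cyclobut-2-en-1-one (racemic) | CO/C(=C\c1cn([Si](C(C)C)(C(C)C)C(C)C)c2ccccc12)C1(O[Si](CC)(CC)CC)C(=O)C(OC)=C1c1c(C(C)(C)C=C)n(C(=O)OC(C)(C)C)c2ccccc12 | intermediate
23 | (3E,5Z)-2,5-dimethoxy-3-[1-Boc-2-(2-methylbut-3-en-2-yl)indol-3-yl]-6-(1-TIPS-indol-3-yl)-4-(triethylsilyloxy)hexa-1,3,5-trien-1-one (dienylketene) | O=C=C(OC)/C(c1c(C(C)(C)C=C)n(C(=O)OC(C)(C)C)c2ccccc12)=C(/O[Si](CC)(CC)CC)\C(OC)=C\c1cn([Si](C(C)C)(C(C)C)C(C)C)c2ccccc12 | intermediate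
24 | 2,5-dimethoxy-3-[1-Boc-2-(2-methylbut-3-en-2-yl)indol-3-yl]-6-(1-TIPS-indol-3-yl)-4-(triethylsilyloxy)cyclohexa-2,4-dien-1-one (racemic) | O=C1C(OC)=C(c2c(C(C)(C)C=C)n(C(=O)OC(C)(C)C)c3ccccc23)C(O[Si](CC)(CC)CC)=C(OC)C1c1cn([Si](C(C)C)(C(C)C)C(C)C)c2ccccc12 | intermediate
25 | 2,5-dimethoxy-3-[1-Boc-2-(2-methylbut-3-en-2-yl)indol-3-yl]-6-(1-TIPS-indol-3-yl)-4-(triethylsilyloxy)phenol | COc1c(O)c(-c2cn([Si](C(C)C)(C(C)C)C(C)C)c3ccccc23)c(OC)c(O[Si](CC)(CC)CC)c1-c1c(C(C)(C)C=C)n(C(=O)OC(C)(C)C)c2ccccc12 | intermediate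
26 | 2,5-dimethoxy-3-[1-Boc-2-(2-methylbut-3-en-2-yl)indol-3-yl]-6-(1H-indol-3-yl)benzene-1,4-diol | COc1c(O)c(-c2c[nH]c3ccccc23)c(OC)c(O)c1-c1c(C(C)(C)C=C)n(C(=O)OC(C)(C)C)c2ccccc12 | intermediate
27 | tert-butyl 3-[4-(1H-indol-3-yl)-2,5-dimethoxy-3,6-dioxocyclohexa-1,4-dien-1-yl]-2-(2-methylbut-3-en-2-yl)indole-1-carboxylate | COC1=C(c2c(C(C)(C)C=C)n(C(=O)OC(C)(C)C)c3ccccc23)C(=O)C(OC)=C(c2c[nH]c3ccccc23)C1=O | intermediate
28 | 2,5-dimethoxy-3-(1H-indol-3-yl)-6-[2-(2-methylbut-3-en-2-yl)-1H-indol-3-yl]cyclohexa-2,5-diene-1,4-dione | C=CC(C)(C)c1[nH]c2ccccc2c1C1=C(OC)C(=O)C(c2c[nH]c3ccccc23)=C(OC)C1=O | target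

**Step count**

Total steps: 11. Longest linear sequence: 8 steps (steps 1, 2, 3, 4, 8, 9, 10, 11).

**Steps most likely to fail**

Step 8. The ortho-tert-alkyl aryllithium 19 may add too slowly to a carbonyl flanked by a fully substituted carbon and be consumed by proton transfer or attack on the carbamate before the 1,2-addition occurs. The fallback reverses the order of the two additions; it sets out from 15 (with 19 made from 8 as before) and comes back at 21. Aryllithium 19 is added first to the unhindered dimethyl squarate 15 and the alkoxide is capped with Me3SiCl to give tert-butyl 3-[2,3-dimethoxy-4-oxo-1-(trimethylsilyloxy)cyclobut-2-en-1-yl]-2-(2-methylbut-3-en-2-yl)indole-1-carboxylate F1. The small vinyllithium 16 is then added to the remaining carbonyl of F1 and the new alkoxide is capped with Et3SiOTf to give the mixed trimethylsilyl/triethylsilyl bis-ether F2. K2CO3 in MeOH at 0 °C should remove only the trimethylsilyl group to give the tertiary indolyl carbinol F3, which is the protonated form of 20. (CF3CO)2O with pyridine converts it into trifluoroacetate 21, which continues as in step 8.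

Step 6. Tin may be delivered to the indole-bearing carbon, or the ynol ether and the stannane may be lost to hydration and protodestannylation on handling. The fallback replaces hydrometalation by olefination and direct α-metalation; it sets out from 9, bypasses steps 5 and 6, and comes back at 16. Bromine–lithium exchange on 9 (t-BuLi) and formylation with DMF gives 1-(triisopropylsilyl)indole-3-carbaldehyde F4. Wittig reaction with Ph3P=CHOMe (from the phosphonium chloride and KN(SiMe3)2) gives, after separation from the (E)-isomer, 3-[(Z)-2-methoxyethenyl]-1-(triisopropylsilyl)indole F5. α-Lithiation of this enol ether (t-BuLi, THF, −78 → −30 °C) gives 16. Any (E)-material carried along would converge later, since the key step erases the alkene geometry.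

Step 11. Cleavage of the hindered carbamate may be slow, with competing base-mediated loss of a quinone methyl ether. The fallback merges thermal carbamate extrusion with the ring expansion; it sets out from 22 and comes back at 28. Heating 22 in 1,2-dichlorobenzene at 180 °C should effect the 4π/6π cascade together with thermolytic loss of 2-methylpropene and CO2 from the N-Boc group, giving 2,5-dimethoxy-3-[2-(2-methylbut-3-en-2-yl)-1H-indol-3-yl]-6-(1-TIPS-indol-3-yl)-4-(triethylsilyloxy)phenol F6. Bu4NF/AcOH followed by Ag2O, as in step 10, then gives 28 directly.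

**Further compounds**

F1 | step 8 | tert-butyl 3-[2,3-dimethoxy-4-oxo-1-(trimethylsilyloxy)cyclobut-2-en-1-yl]-2-(2-methylbut-3-en-2-yl)indole-1-carboxylate (racemic) | COC1=C(OC)C(O[Si](C)(C)C)(c2c(C(C)(C)C=C)n(C(=O)OC(C)(C)C)c3ccccc23)C1=O
F2 | step 8 | mixed bis-silyl ether: 3,4-dimethoxy-cyclobut-3-ene bearing 1-(trimethylsilyloxy)-1-[1-Boc-2-(2-methylbut-3-en-2-yl)indol-3-yl] and 2-(triethylsilyloxy)-2-[(Z)-1-methoxy-2-(1-TIPS-indol-3-yl)ethenyl] (diastereomer mixture) | CO/C(=C\c1cn([Si](C(C)C)(C(C)C)C(C)C)c2ccccc12)C1(O[Si](CC)(CC)CC)C(O[Si](C)(C)C)(c2c(C(C)(C)C=C)n(C(=O)OC(C)(C)C)c3ccccc23)C(OC)=C1OC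
F3 | step 8 | the corresponding free tertiary indolyl carbinol (protonated 20; diastereomer mixture) | CO/C(=C\c1cn([Si](C(C)C)(C(C)C)C(C)C)c2ccccc12)C1(O[Si](CC)(CC)CC)C(O)(c2c(C(C)(C)C=C)n(C(=O)OC(C)(C)C)c3ccccc23)C(OC)=C1OC
F4 | step 6 | 1-(triisopropylsilyl)indole-3-carbaldehyde | O=Cc1cn([Si](C(C)C)(C(C)C)C(C)C)c2ccccc12
F5 | step 6 | 3-[(Z)-2-methoxyethenyl]-1-(triisopropylsilyl)indole | CO/C=C\c1cn([Si](C(C)C)(C(C)C)C(C)C)c2ccccc12
F6 | step 11 | 2,5-dimethoxy-3-[2-(2-methylbut-3-en-2-yl)-1H-indol-3-yl]-6-(1-TIPS-indol-3-yl)-4-(triethylsilyloxy)phenol | COc1c(O)c(-c2cn([Si](C(C)C)(C(C)C)C(C)C)c3ccccc23)c(OC)c(O[Si](CC)(CC)CC)c1-c1c(C(C)(C)C=C)[nH]c2ccccc12
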